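# Proposed total synthesis of CNP0202038.1 (compound 19)

Chain numbering C1–C15 is used throughout. O-a is the oxygen between C6 and C10, O-b the oxygen between C7 and C13. Ring A is the tetrahydropyran O-a/C6/C7/C8/C9/C10, ring B the oxocane O-b/C7/C8/C9/C10/C11/C12/C13.

## Analysis of the target

The target 19 is a C15 chain tied twice by ether oxygens, so that rings A and B share C7–C8–C9–C10 and form a 2,7-dioxabicyclo[4.2.2]decane with bridgeheads C7 and C10. There are six stereocentres (6R,7R,9S,10S,12S,13R). On ring A the four substituents (C5 at C6, O-b at C7, Br at C9, C11 at C10) are all cis, so ring A is held as a boat whose 1,4-positions C7 and C10 carry the four-atom bridge O-b–C13–C12–C11. The ethyl group at C13 is cis to the C7–C6 bond across ring B and trans to the bromine at C12; each bromine sits next to an ether carbon (C9 next to C10, C12 next to C13). Sensitive groups are the two secondary bromides (elimination, participation by neighbouring ether oxygens) and the (E)-pent-2-en-4-ynyl side chain with its terminal alkyne. The hard points are the eight-membered ring closed as a bridge over a boat, and the O-a–C10 bond: an oxygen on C6 that cyclises onto a C9=C10 unit reaches C9 through a five-membered and C10 through a six-membered transition state, and the smaller ring is the expected one. The feature used here is that C10 is the anomeric-type carbon of ring A (bonded to O-a, flanked by the heteroatom-bearing C9), and that C11 is alpha to C12, which also carries a heteroatom. C10 can therefore be the oxocarbenium carbon of a glycal-derived ring A, C9 the carbon that receives an electrophilic oxygen, and C11 the alpha-carbon of a C12 ketone.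

## Retrosynthetic reasoning

**Side chain (19 → 18 → 17 → 16).** The terminal C–H is masked as a silyl alkyne (18), the C3–C2 bond is cut to the E-alkenyl boronate 17, and the C4=C3 bond is cut to the allyl compound 16. The enyne is made last because it would not survive epoxidation, strong base and Lewis acid. Only an inert allyl group (C5–C4=C3) has to ride through the route. The forward steps must give the E-alkene and must not touch the bromides.

**Both C–Br bonds (16 → 15 → 14).** The two bromides are cut back to the diol 15, to be replaced in one double SN2 operation with inversion. This fixes 15 as 9R,12R. The C12 carbinol is traced to the ketone 14; the reduction must come from the face away from the C13 ethyl group.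

**The bridge, C10–C11 (14 → 10).** This is the only bond of the four-atom bridge that joins a nucleophilic carbon (C11, alpha to the C12 ketone) to the anomeric carbon of ring A. Cutting it removes ring B and leaves the monocyclic dihydropyran 10, in which O-a is already bonded to C10. The 5-exo/6-endo question therefore never arises. Forward, the enol ether C9=C10 must be epoxidised on the face opposite to the C6 and C7 substituents, and the tethered enol silane must then capture the C10 oxocarbenium ion from the O-b face. C9–O, C10–C11, ring B and the C12 carbonyl are thus delivered together.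

**Ring A, O-a–C10 (10 → 9).** The enol ether is cut to the alkynol 9. The forward cycloisomerisation must add the C6 hydroxyl to the terminal alkyne carbon only, which a metal vinylidene guarantees.

**The ketone tether and O-a protection (9 → 8 → 7).** The methyl ketone C11–C12 is traced to the lactone 7, in which O-a acylates C12. This ring protects O-a, keeps C13 configurationally safe, and is opened by one methyl nucleophile to give the ketone and the free C6 hydroxyl at once.

**C5–C4, O-b–C13 and C8–C9 (7 → 5 → 4 + 2 → 3; 2 → 1).** The allyl arm is cut at C5–C4 (epoxide opening by a vinyl metal). The ether O-b–C13 is cut to the epoxy alcohol 4 and the triflate 2, with SN2 inversion setting C13. The alkyne is cut at C8–C9 (epoxide opening by a silyl acetylide). Both carbinol stereocentres C6 and C7 thus come from the C2-symmetric bis-epoxide 3, and C13 from the hydroxy ester 1. No stereocentre of the carbon skeleton has to be made by an asymmetric reaction before the key step.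

## Alternatives that were turned down

**Alternative 1: (textbook) transannular bromoetherification.** Disconnection of O-a–C10 and C9–Br leads to the oxocene alcohol A1 (ring B first, by ring-closing metathesis). The forward key step is bromonium formation on the Z-alkene C9=C10 and capture by the C6 hydroxyl. It was turned down because both alkene carbons are secondary and electronically alike, and the hydroxyl reaches C9 through a five-membered transition state. The 5-exo mode should therefore win and give the isomeric 2,8-dioxabicyclo[5.2.1]decane A2 instead of the target. The same 5-versus-6 bias holds for epoxide or cyclic-sulfate variants, and A1 itself costs a long sequence.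

**Alternative 2: ring expansion of a vinyl ketal through an oxonium ylide.** O-a–C10 and C10–C11 are cut together. The precursor is the diazoketone A3, a 2-ethyl-2-vinyl-1,3-dioxolane of the C6/C7 diol. A metal carbenoid at C10 would form the ylide at O-a, and a [2,3]-shift of the ketal vinyl group would give the whole bicycle A4 in one step. It was turned down on mechanism. O-b is one atom closer to the carbenoid (five-membered ylide) and is bonded to the same allylic ketal carbon, so its ylide has the same [2,3] exit and leads to the isomeric skeleton A5. Any precursor that forms C10–C11 in this way with O-b–C13 in place makes O-b allylic, so the flaw is structural and not a matter of catalyst. The ketal carbon is in addition an uncontrolled stereocentre.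

**Alternative 3: transannular oxa-Michael addition.** O-a–C10 is cut from the bicyclic ketone A7 back to the oxocenone A6 (C10=C11–C12=O, made by ring-closing metathesis). This fixes the regiochemistry, since only C10 is a beta-carbon. It was turned down because the C9 stereocentre must then be built separately in the acyclic chain. The metathesis would also have to distinguish three alkenes or the arm would have to be masked. Finally, the addition is reversible and gives a boat-shaped ring A next to an enolisable ketone, so the position of the equilibrium is uncertain, and the route is longer.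

Key step: step 8

Assumption: (2R,2'R)-2,2'-bioxirane and methyl (2S)-2-hydroxybutanoate are taken as purchasable enantiopure materials; dimethyldioxirane (DMDO) is used as its freshly prepared acetone solution.

## Route

Step 1
Reactants: 1 methyl (2S)-2-hydroxybutanoate
Product: 2 methyl (2S)-2-{[(trifluoromethyl)sulfonyl]oxy}butanoate
Conditions: Tf2O, 2,6-lutidine, CH2Cl2, −78 → 0 °C
Reagents that add atoms: trifluoromethanesulfonic anhydride, O=S(=O)(OS(=O)(=O)C(F)(F)F)C(F)(F)F
Why: O-Sulfonylation of the secondary alcohol with retention at carbon; the alpha-ester triflate is a very reactive SN2 electrophile and is used at once.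

Step 2
Reactants: 3 (2R,2'R)-2,2'-bioxirane
Product: 4 (1R)-1-[(2R)-oxiran-2-yl]-4-(trimethylsilyl)but-3-yn-1-ol
Conditions: Me3SiC≡CH, n-BuLi, THF, −78 °C; BF3·OEt2; 3 (3 equiv), −78 °C; H2O
Reagents that add atoms: ethynyltrimethylsilane, C#C[Si](C)(C)C
Why: BF3-assisted opening of one terminal epoxide carbon (C8) by the lithium acetylide leaves both stereocentres of the C2-symmetric bis-epoxide untouched. The excess of 3 limits double opening, and the low temperature and the boron-bound alkoxide prevent epoxide migration.

Step 3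
Reactants: 4 (1R)-1-[(2R)-oxiran-2-yl]-4-(trimethylsilyl)but-3-yn-1-ol; 2 methyl (2S)-2-{[(trifluoromethyl)sulfonyl]oxy}butanoate
Product: 5 methyl (2R)-2-{[(1R)-1-[(2R)-oxiran-2-yl]-4-(trimethylsilyl)but-3-yn-1-yl]oxy}butanoate
Conditions: NaH, THF, −30 → 0 °C (4 and 2 premixed)
Reagents that add atoms: none
Why: Williamson-type etherification in which the C7 alkoxide displaces triflate by SN2 with inversion, which sets C13 as R. The electrophile is present before the base so that alkylation outruns migration of the neighbouring epoxide (Payne rearrangement).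

Step 4
Reactants: 5 methyl (2R)-2-{[(1R)-1-[(2R)-oxiran-2-yl]-4-(trimethylsilyl)but-3-yn-1-yl]oxy}butanoate
Product: 7 (3R,5R,6R)-3-ethyl-6-(prop-2-en-1-yl)-5-[3-(trimethylsilyl)prop-2-yn-1-yl]-1,4-dioxan-2-one, via hydroxy ester 6 (not isolated)
Conditions: CH2=CHMgBr, CuI (cat.), THF, −40 °C; AcOH; PPTS (cat.), PhMe, 60 °C
Reagents that add atoms: vinylmagnesium bromide, C=C[Mg]Br
Why: Copper-catalysed Grignard opening of the terminal epoxide at its CH2 carbon (C5) installs the allyl arm and frees the C6 hydroxyl without touching C6. Mild acid then closes this hydroxyl onto the methyl ester to give the six-membered lactone, which protects O-a and masks the future ketone.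

Step 5
Reactants: 7 (3R,5R,6R)-3-ethyl-6-(prop-2-en-1-yl)-5-[3-(trimethylsilyl)prop-2-yn-1-yl]-1,4-dioxan-2-one
Product: 8 (3R)-3-{[(4R,5R)-5-hydroxy-1-(trimethylsilyl)oct-7-en-1-yn-4-yl]oxy}pentan-2-one (largely present as its cyclic hemiketal)
Conditions: MeLi (1.1 equiv), THF, −78 °C; H2O
Reagents that add atoms: methyllithium, [Li]C
Why: One equivalent of methyllithium adds to the lactone carbonyl, and the lithium lactolate resists a second addition at low temperature. Work-up releases the methyl ketone (C11–C12) and the C6 hydroxyl together.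

Step 6
Reactants: 8 (3R)-3-{[(4R,5R)-5-hydroxy-1-(trimethylsilyl)oct-7-en-1-yn-4-yl]oxy}pentan-2-one
Product: 9 (3R)-3-{[(4R,5R)-5-hydroxyoct-7-en-1-yn-4-yl]oxy}pentan-2-one
Conditions: K2CO3 (cat.), MeOH, 0 °C → rt
Reagents that add atoms: none
Why: Base-catalysed methanolysis of the alkynyl C–Si bond; the ketone is mostly masked as the hemiketal, which shields the alpha-alkoxy stereocentre C13 from epimerisation.

Step 7
Reactants: 9 (3R)-3-{[(4R,5R)-5-hydroxyoct-7-en-1-yn-4-yl]oxy}pentan-2-one
Product: 10 (3R)-3-{[(2R,3R)-2-(prop-2-en-1-yl)-3,4-dihydro-2H-pyran-3-yl]oxy}pentan-2-one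
Conditions: W(CO)6 (25 mol %), DABCO, THF, hν (350 nm), 60 °C
Reagents that add atoms: none
Why: Photogenerated W(CO)5 turns the terminal alkyne into a tungsten vinylidene whose alpha-carbon (C10) is attacked by the C6 hydroxyl (endo-selective alkynol cycloisomerisation to a glycal). Ring A therefore closes only in the 6-endo sense, and no stereocentre is touched.

Step 8
Reactants: 10 (3R)-3-{[(2R,3R)-2-(prop-2-en-1-yl)-3,4-dihydro-2H-pyran-3-yl]oxy}pentan-2-one
Product: 14 (1R,3R,6S,8R,10R)-3-ethyl-10-hydroxy-8-(prop-2-en-1-yl)-2,7-dioxabicyclo[4.2.2]decan-4-one, via anhydro sugar 11 (not isolated), via silyl enol ether 12 (not isolated), via silyl ether 13 (not isolated)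
Conditions: DMDO, acetone–CH2Cl2, −78 → 0 °C, evaporate; LiN(i-Pr)2, THF, −78 °C, then Me3SiCl, evaporate; Me3SiOTf (20 mol %), CH2Cl2 (0.005 M), −78 → −30 °C; 0.5 M HCl, THF, 0 °C
Reagents that add atoms: dimethyldioxirane, CC1(C)OO1
Why: Dimethyldioxirane should epoxidise the electron-rich enol ether C9=C10 far faster than the terminal alkene and from the face opposite to the two cis substituents at C6 and C7, giving the 1,2-anhydro sugar 11 and placing the C9 oxygen on the face from which later inversion leads to the bromide. Kinetic deprotonation at the methyl group (C11) and silylation give the silyl enol ether 12; the hindered alpha-alkoxy methine C13 should not be deprotonated, which matters because a C13 enolate would close a six-membered ring instead. Catalytic Me3SiOTf silylates the epoxide oxygen and opens it to the ring A oxocarbenium ion at C10, which the tethered enol ether attacks through C11 in an 8-(enolendo)-exo-trig Mukaiyama-type closure; silyl transfer regenerates the catalyst and leaves the C12 ketone and the C9 silyl ether 13. The closest known reaction type is the Lewis-acid-mediated C-glycosylation of glycal epoxides and related glycosyl donors with silyl enol ethers, run here intramolecularly. C10 is controlled by the tether: O-b stands on C7 on one face of ring A, so C11 can arrive only cis to C7–O-b and anti to the epoxide oxygen, which gives 10S next to 9R. Ring B is thus closed as a 1,4-bridge over a boat-like oxocarbenium conformation of ring A, while the O-a–C10 bond, the one a bromoetherification would get wrong, is present from the start. The step needs intramolecular capture to beat oligomerisation, which high dilution and the short three-bond tether should secure; attack through the enol oxygen would give an anomeric enol ether that reionises under the same Lewis acid, so the C-bonded ketone is the sink. Mild acid work-up cleaves the silyl ether to 14.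

Step 9
Reactants: 14 (1R,3R,6S,8R,10R)-3-ethyl-10-hydroxy-8-(prop-2-en-1-yl)-2,7-dioxabicyclo[4.2.2]decan-4-one
Product: 15 (1R,3R,4R,6S,8R,10R)-3-ethyl-8-(prop-2-en-1-yl)-2,7-dioxabicyclo[4.2.2]decane-4,10-diol
Conditions: LiBH(s-Bu)3, THF, −78 °C; H2O
Reagents that add atoms: none
Why: The bulky hydride should attack the C12 ketone from the face turned to the C8–C9 bridge, away from the C13 ethyl group and the C6 side chain (substrate-controlled reduction of a cyclic alpha-alkoxy ketone). This gives the 12R alcohol cis to ethyl.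

Step 10
Reactants: 15 (1R,3R,4R,6S,8R,10R)-3-ethyl-8-(prop-2-en-1-yl)-2,7-dioxabicyclo[4.2.2]decane-4,10-diol
Product: 16 (1R,3R,4S,6S,8R,10S)-4,10-dibromo-3-ethyl-8-(prop-2-en-1-yl)-2,7-dioxabicyclo[4.2.2]decane
Conditions: CBr4, P(n-C8H17)3, PhMe, 70 °C
Reagents that add atoms: tetrabromomethane, BrC(Br)(Br)Br
Why: Double Appel bromination in which both oxyphosphonium groups are displaced by bromide with inversion, turning 9R,12R into 9S,12S. Neither leaving group has an antiperiplanar ring oxygen, so participation and ring contraction are not expected.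

Step 11
Reactants: 16 (1R,3R,4S,6S,8R,10S)-4,10-dibromo-3-ethyl-8-(prop-2-en-1-yl)-2,7-dioxabicyclo[4.2.2]decane
Product: 17 2-{(1E)-3-[(1R,3R,4S,6S,8R,10S)-4,10-dibromo-3-ethyl-2,7-dioxabicyclo[4.2.2]decan-8-yl]prop-1-en-1-yl}-4,4,5,5-tetramethyl-1,3,2-dioxaborolane
Conditions: CH2=CH–B(pin), second-generation Grubbs catalyst (5 mol %), CH2Cl2, 40 °C
Reagents that add atoms: 4,4,5,5-tetramethyl-2-vinyl-1,3,2-dioxaborolane, C=CB1OC(C)(C)C(C)(C)O1
Why: Cross-metathesis of the unhindered terminal alkene with the vinyl boronate should give the E-alkenyl boronate under thermodynamic control; ethers and secondary bromides are inert to the ruthenium carbene.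

Step 12
Reactants: 17 2-{(1E)-3-[(1R,3R,4S,6S,8R,10S)-4,10-dibromo-3-ethyl-2,7-dioxabicyclo[4.2.2]decan-8-yl]prop-1-en-1-yl}-4,4,5,5-tetramethyl-1,3,2-dioxaborolane
Product: 18 {(3E)-5-[(1R,3R,4S,6S,8R,10S)-4,10-dibromo-3-ethyl-2,7-dioxabicyclo[4.2.2]decan-8-yl]pent-3-en-1-yn-1-yl}trimethylsilane
Conditions: Me3SiC≡CBr, Pd(PPh3)4 (5 mol %), K3PO4, THF–H2O, rt
Reagents that add atoms: (bromoethynyl)trimethylsilane, BrC#C[Si](C)(C)C
Why: Suzuki–Miyaura coupling of the alkenyl boronate with the bromoalkyne forms C3–C2 with retention of the E geometry. Oxidative addition of zerovalent palladium to the sp C–Br bond is much faster than to the secondary alkyl bromides.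

Step 13
Reactants: 18 {(3E)-5-[(1R,3R,4S,6S,8R,10S)-4,10-dibromo-3-ethyl-2,7-dioxabicyclo[4.2.2]decan-8-yl]pent-3-en-1-yn-1-yl}trimethylsilane
Product: 19 (1R,3R,4S,6S,8R,10S)-4,10-dibromo-3-ethyl-8-[(2E)-pent-2-en-4-yn-1-yl]-2,7-dioxabicyclo[4.2.2]decane
Conditions: K2CO3 (cat.), MeOH, 0 °C
Reagents that add atoms: none
Why: Mild methanolysis of the alkynylsilane frees the terminal enyne without touching the secondary bromides; the product is the target (6R,7R,9S,10S,12S,13R in chain numbering).

## Compound list

1 | methyl (2S)-2-hydroxybutanoate | CC[C@H](O)C(=O)OC | starting material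
2 | methyl (2S)-2-{[(trifluoromethyl)sulfonyl]oxy}butanoate | CC[C@H](OS(=O)(=O)C(F)(F)F)C(=O)OC | intermediate
3 | (2R,2'R)-2,2'-bioxirane | O1C[C@@H]1[C@H]1CO1 | starting material
4 | (1R)-1-[(2R)-oxiran-2-yl]-4-(trimethylsilyl)but-3-yn-1-ol | O[C@H](CC#C[Si](C)(C)C)[C@H]1CO1 | intermediate
5 | methyl (2R)-2-{[(1R)-1-[(2R)-oxiran-2-yl]-4-(trimethylsilyl)but-3-yn-1-yl]oxy}butanoate | COC(=O)[C@@H](CC)O[C@H](CC#C[Si](C)(C)C)[C@H]1CO1 | intermediate
6 | methyl (2R)-2-{[(4R,5R)-5-hydroxy-1-(trimethylsilyl)oct-7-en-1-yn-4-yl]oxy}butanoate | COC(=O)[C@@H](CC)O[C@H](CC#C[Si](C)(C)C)[C@H](O)CC=C | intermediate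
7 | (3R,5R,6R)-3-ethyl-6-(prop-2-en-1-yl)-5-[3-(trimethylsilyl)prop-2-yn-1-yl]-1,4-dioxan-2-one | C=CC[C@H]1OC(=O)[C@@H](CC)O[C@@H]1CC#C[Si](C)(C)C | intermediate
8 | (3R)-3-{[(4R,5R)-5-hydroxy-1-(trimethylsilyl)oct-7-en-1-yn-4-yl]oxy}pentan-2-one (open form of the hemiketal) | C=CC[C@@H](O)[C@@H](CC#C[Si](C)(C)C)O[C@H](CC)C(C)=O | intermediate
9 | (3R)-3-{[(4R,5R)-5-hydroxyoct-7-en-1-yn-4-yl]oxy}pentan-2-one | C=CC[C@@H](O)[C@@H](CC#C)O[C@H](CC)C(C)=O | intermediate
10 | (3R)-3-{[(2R,3R)-2-(prop-2-en-1-yl)-3,4-dihydro-2H-pyran-3-yl]oxy}pentan-2-one | C=CC[C@H]1OC=CC[C@H]1O[C@H](CC)C(C)=O | intermediate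
11 | (3R)-3-{[(1S,3R,4R,6R)-3-(prop-2-en-1-yl)-2,7-dioxabicyclo[4.1.0]heptan-4-yl]oxy}pentan-2-one | C=CC[C@H]1O[C@@H]2O[C@@H]2C[C@H]1O[C@H](CC)C(C)=O | intermediate
12 | (1S,3R,4R,6R)-3-(prop-2-en-1-yl)-4-({(3R)-2-[(trimethylsilyl)oxy]pent-1-en-3-yl}oxy)-2,7-dioxabicyclo[4.1.0]heptane | C=CC[C@H]1O[C@@H]2O[C@@H]2C[C@H]1O[C@H](CC)C(=C)O[Si](C)(C)C | intermediate
13 | (1R,3R,6S,8R,10R)-3-ethyl-8-(prop-2-en-1-yl)-10-[(trimethylsilyl)oxy]-2,7-dioxabicyclo[4.2.2]decan-4-one | C=CC[C@H]1O[C@H]2CC(=O)[C@@H](CC)O[C@@H]1C[C@H]2O[Si](C)(C)C | intermediate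
14 | (1R,3R,6S,8R,10R)-3-ethyl-10-hydroxy-8-(prop-2-en-1-yl)-2,7-dioxabicyclo[4.2.2]decan-4-one | C=CC[C@H]1O[C@H]2CC(=O)[C@@H](CC)O[C@@H]1C[C@H]2O | intermediate
15 | (1R,3R,4R,6S,8R,10R)-3-ethyl-8-(prop-2-en-1-yl)-2,7-dioxabicyclo[4.2.2]decane-4,10-diol | C=CC[C@H]1O[C@H]2C[C@@H](O)[C@@H](CC)O[C@@H]1C[C@H]2O | intermediate
16 | (1R,3R,4S,6S,8R,10S)-4,10-dibromo-3-ethyl-8-(prop-2-en-1-yl)-2,7-dioxabicyclo[4.2.2]decane | C=CC[C@H]1O[C@H]2C[C@H](Br)[C@@H](CC)O[C@@H]1C[C@@H]2Br | intermediate
17 | 2-{(1E)-3-[(1R,3R,4S,6S,8R,10S)-4,10-dibromo-3-ethyl-2,7-dioxabicyclo[4.2.2]decan-8-yl]prop-1-en-1-yl}-4,4,5,5-tetramethyl-1,3,2-dioxaborolane | CC1(C)OB(/C=C/C[C@H]2O[C@H]3C[C@H](Br)[C@@H](CC)O[C@@H]2C[C@@H]3Br)OC1(C)C | intermediate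
18 | {(3E)-5-[(1R,3R,4S,6S,8R,10S)-4,10-dibromo-3-ethyl-2,7-dioxabicyclo[4.2.2]decan-8-yl]pent-3-en-1-yn-1-yl}trimethylsilane | C[Si](C)(C)C#C/C=C/C[C@H]1O[C@H]2C[C@H](Br)[C@@H](CC)O[C@@H]1C[C@@H]2Br | intermediate
19 | (1R,3R,4S,6S,8R,10S)-4,10-dibromo-3-ethyl-8-[(2E)-pent-2-en-4-yn-1-yl]-2,7-dioxabicyclo[4.2.2]decane | C#C/C=C/C[C@H]1O[C@H]2C[C@H](Br)[C@@H](CC)O[C@@H]1C[C@@H]2Br | target

## Step count and least certain steps

Total: 13 steps. Longest linear sequence: 12 steps (3 to 19, steps 2–13); step 1 is a one-step branch.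

**Step 8 (key step).** The ring closure may lose to oligomerisation or to elimination at the activated anomeric centre, the anhydro sugar may be hydrolysed by adventitious water, or enolisation may leak to C13 and close a six-membered ring. Fallback: from 10, epoxidation and addition of water would give the 2-hydroxy lactol (3R)-3-{[(2R,3R,5R)-5,6-dihydroxy-2-(prop-2-en-1-yl)oxan-3-yl]oxy}pentan-2-one F1. Its open-chain aldehyde can then undergo an amine-catalysed aldol condensation with the tethered methyl ketone followed by oxa-Michael addition of the C6 hydroxyl (pyrrolidine/AcOH or L-proline, MeOH). This thermodynamically driven C-glycosidation cascade comes back to the route at 14.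

**Step 3.** The alkoxide of 4 may undergo epoxide migration before it is alkylated, and the triflate may suffer elimination or racemisation by the base. Fallback: from 3, the order of the two epoxide openings is reversed. The vinyl Grignard/CuI opening gives (1R)-1-[(2R)-oxiran-2-yl]but-3-en-1-ol F2. Its hydroxyl is capped without alkoxide formation (4-methoxybenzyl trichloroacetimidate, La(OTf)3 cat.) as the 4-methoxybenzyl ether F3. The silyl acetylide then opens the remaining epoxide to (4R,5R)-5-[(4-methoxybenzyl)oxy]-1-(trimethylsilyl)oct-7-en-1-yn-4-ol F4, whose alkoxide has no neighbouring epoxide. Etherification with 2 gives the ether ester F5. Oxidative removal of the benzyl ether (DDQ) frees the C6 hydroxyl, which lactonises to 7, where the route is rejoined.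

**Step 7.** The photolysed metal carbonyl may isomerise the terminal alkene of the allyl arm, and the hemiketal may hold back the hydroxyl needed for ring closure. Fallback: from 9, ruthenium-catalysed anti-Markovnikov hydration of the alkyne ([CpRu(MeCN)3]PF6 with 5,5'-bis(trifluoromethyl)-2,2'-bipyridine, aqueous solvent) gives the aldehyde, which closes to the lactol (3R)-3-{[(2R,3R)-6-hydroxy-2-(prop-2-en-1-yl)oxan-3-yl]oxy}pentan-2-one F6. Dehydration (MsCl, Et3N, then warming) returns to the route at 10.

**Step 10.** Substitution at the bridged secondary centre C9 may be slow, so that elimination or skeletal rearrangement of the oxyphosphonium intermediates competes. Fallback: from 15, activation and displacement are separated. The bis(trifluoromethanesulfonate) F7 is formed at low temperature (Tf2O, pyridine) and displaced with n-Bu4NBr in toluene, a plain SN2 reaction on an isolated sulfonate, which comes back at 16.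

**Step 12.** Protodeboronation, homocoupling of the bromoalkyne or early loss of the silyl group may erode the coupling. Fallback: from 17, iododeboronation with retention (I2, NaOH, THF–H2O, 0 °C) gives the E-vinyl iodide (1R,3R,4S,6S,8R,10S)-4,10-dibromo-3-ethyl-8-[(2E)-3-iodoprop-2-en-1-yl]-2,7-dioxabicyclo[4.2.2]decane F8. Sonogashira coupling with ethynyltrimethylsilane (Pd(PPh3)4, CuI, i-Pr2NH) then comes back at 18.

## Further compounds

F1 | step 8 | (3R)-3-{[(2R,3R,5R)-5,6-dihydroxy-2-(prop-2-en-1-yl)oxan-3-yl]oxy}pentan-2-one (anomeric mixture) | C=CC[C@H]1OC(O)[C@H](O)C[C@H]1O[C@H](CC)C(C)=O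
F2 | step 3 | (1R)-1-[(2R)-oxiran-2-yl]but-3-en-1-ol | C=CC[C@@H](O)[C@H]1CO1
F3 | step 3 | (2R)-2-{(1R)-1-[(4-methoxybenzyl)oxy]but-3-en-1-yl}oxirane | C=CC[C@@H](OCc1ccc(OC)cc1)[C@H]1CO1
F4 | step 3 | (4R,5R)-5-[(4-methoxybenzyl)oxy]-1-(trimethylsilyl)oct-7-en-1-yn-4-ol | C=CC[C@@H](OCc1ccc(OC)cc1)[C@H](O)CC#C[Si](C)(C)C
F5 | step 3 | methyl (2R)-2-{[(4R,5R)-5-[(4-methoxybenzyl)oxy]-1-(trimethylsilyl)oct-7-en-1-yn-4-yl]oxy}butanoate | C=CC[C@@H](OCc1ccc(OC)cc1)[C@@H](CC#C[Si](C)(C)C)O[C@H](CC)C(=O)OC
F6 | step 7 | (3R)-3-{[(2R,3R)-6-hydroxy-2-(prop-2-en-1-yl)oxan-3-yl]oxy}pentan-2-one (anomeric mixture) | C=CC[C@H]1OC(O)CC[C@H]1O[C@H](CC)C(C)=O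
F7 | step 10 | (1R,3R,4R,6S,8R,10R)-3-ethyl-8-(prop-2-en-1-yl)-2,7-dioxabicyclo[4.2.2]decane-4,10-diyl bis(trifluoromethanesulfonate) | C=CC[C@H]1O[C@H]2C[C@@H](OS(=O)(=O)C(F)(F)F)[C@@H](CC)O[C@@H]1C[C@H]2OS(=O)(=O)C(F)(F)F
F8 | step 12 | (1R,3R,4S,6S,8R,10S)-4,10-dibromo-3-ethyl-8-[(2E)-3-iodoprop-2-en-1-yl]-2,7-dioxabicyclo[4.2.2]decane | I/C=C/C[C@H]1O[C@H]2C[C@H](Br)[C@@H](CC)O[C@@H]1C[C@@H]2Br
A1 | alternative 1 | (1R,3E)-1-[(2R,4Z,7S,8R)-7-bromo-8-ethyl-3,6,7,8-tetrahydro-2H-oxocin-2-yl]hex-3-en-5-yn-1-ol | C#C/C=C/C[C@@H](O)[C@H]1C/C=C\C[C@H](Br)[C@@H](CC)O1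
A2 | alternative 1 | 5-exo isomer: 4,6-dibromo-3-ethyl-9-[(2E)-pent-2-en-4-yn-1-yl]-2,8-dioxabicyclo[5.2.1]decane (stereochemistry as in the SMILES) | C#C/C=C/C[C@H]1O[C@@H]2C[C@H]1O[C@H](CC)[C@@H](Br)C[C@H]2Br
A3 | alternative 2 | methyl 2-[(4R,5R)-5-(3-diazo-2-oxopropyl)-2-ethenyl-2-ethyl-1,3-dioxolan-4-yl]acetate (vinyl cis to the diazoketone arm) | COC(=O)C[C@H]1O[C@](CC)(C=C)O[C@@H]1CC(=O)C=[N+]=[N-]
A4 | alternative 2 | methyl 2-[(1R,6S,8R)-3-ethyl-10-oxo-2,7-dioxabicyclo[4.2.2]dec-3-en-8-yl]acetate | COC(=O)C[C@H]1O[C@H]2CC=C(CC)O[C@@H]1CC2=O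
A5 | alternative 2 | isomeric 2,10-dioxabicyclo[5.2.1]decenone from the ylide at O-b (stereochemistry as in the SMILES) | COC(=O)C[C@H]1OC(CC)=CC[C@H]2O[C@@H]1CC2=O
A6 | alternative 3 | (2R,4Z,6R,8R)-6-[(tert-butyldimethylsilyl)oxy]-2-ethyl-8-[(1R)-1-hydroxybut-3-en-1-yl]-7,8-dihydro-2H-oxocin-3(6H)-one | C=CC[C@@H](O)[C@H]1C[C@@H](O[Si](C)(C)C(C)(C)C)/C=C\C(=O)[C@@H](CC)O1
A7 | alternative 3 | (1R,3R,6S,8R,10R)-10-[(tert-butyldimethylsilyl)oxy]-3-ethyl-8-(prop-2-en-1-yl)-2,7-dioxabicyclo[4.2.2]decan-4-one | C=CC[C@H]1O[C@H]2CC(=O)[C@@H](CC)O[C@@H]1C[C@H]2O[Si](C)(C)C(C)(C)C
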